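The route rests on cutting the C4–C5 bond of the tetrahydrofuran ring (O1, C2–C5). C5 is an unsubstituted CH2 between O1 and C4, so it can be carried as the methylene of a methoxymethyl ether on the C2 oxygen and joined to the near carbon of an (E)-styrene on C3. In one operation a Lewis acid ionises that ether, the oxocarbenium ion closes the ring onto the styrene, and the C3 ester traps the benzylic cation as a cis-fused γ-lactone, which fixes C4 relative to C3. The substrate is a methyl 2-benzyloxy-2-[aryl(methoxymethoxy)methyl]-4-arylbut-3-enoate; the lactone later becomes the C3 hydroxymethyl and C4 benzyl groups.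

Key step: step 9

Remark: β-isocupreidine is assumed to give the (R)-configured Morita–Baylis–Hillman adduct from aryl aldehydes, as is usual for this catalyst; ring numbering throughout is O1, C2 (aryl), C3 (carbinol), C4 (benzyl), C5, and OTs/tosyloxy means (4-methylphenyl)sulfonyloxy.

Step 1
Reactants: 1 vanillin
Product: 2 4-formyl-2-methoxyphenyl 4-methylbenzenesulfonate
Conditions: TsCl, Et3N, DMAP (cat.), CH2Cl2, 0 °C → rt
Reagents that add atoms: p-toluenesulfonyl chloride, Cc1ccc(S(=O)(=O)Cl)cc1
Why: Sulfonylation of the only hydroxyl group (phenol tosylation); the tosylate is electron-withdrawing, which later disfavours ionisation at benzylic C2, and unlike a mesylate it has no acidic α-hydrogens for the basic step 8.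

Step 2
Reactants: 2 4-formyl-2-methoxyphenyl 4-methylbenzenesulfonate; 3 1,1,1,3,3,3-hexafluoropropan-2-yl prop-2-enoate
Product: 4 1,1,1,3,3,3-hexafluoropropan-2-yl (R)-2-{hydroxy[3-methoxy-4-(tosyloxy)phenyl]methyl}prop-2-enoate
Conditions: β-isocupreidine (10 mol %), DMF, −55 °C
Reagents that add atoms: none
Why: Asymmetric Morita–Baylis–Hillman reaction of an activated aryl aldehyde with the fluoroalkyl acrylate, in which the hydrogen-bonding cinchona catalyst should set the carbinol centre (future C2) as R; chromatography removes the dioxanone by-product typical of this reaction.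

Step 3
Reactants: 4 1,1,1,3,3,3-hexafluoropropan-2-yl (R)-2-{hydroxy[3-methoxy-4-(tosyloxy)phenyl]methyl}prop-2-enoate
Product: 5 methyl (R)-2-{hydroxy[3-methoxy-4-(tosyloxy)phenyl]methyl}prop-2-enoate
Conditions: NaOMe (0.1 equiv), MeOH, −20 → 0 °C
Reagents that add atoms: methanol, CO
Why: Base-catalysed transesterification of the activated hexafluoroisopropyl ester, which should be fast enough in the cold that neither the carbinol centre nor the aryl tosylate is disturbed.

Step 4
Reactants: 5 methyl (R)-2-{hydroxy[3-methoxy-4-(tosyloxy)phenyl]methyl}prop-2-enoate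
Product: 6 methyl (R)-2-{(methoxymethoxy)[3-methoxy-4-(tosyloxy)phenyl]methyl}prop-2-enoate
Conditions: MOMCl, i-Pr2NEt, CH2Cl2, 0 °C → rt
Reagents that add atoms: chloromethyl methyl ether, COCCl
Why: Alkoxymethylation of the secondary alcohol under amine-base conditions (MOM protection); the group later serves as chelating group in step 7 and as the source of C5 in step 9.

Step 5
Reactants: 6 methyl (R)-2-{(methoxymethoxy)[3-methoxy-4-(tosyloxy)phenyl]methyl}prop-2-enoate
Product: 8 methyl (R)-3-(methoxymethoxy)-3-[3-methoxy-4-(tosyloxy)phenyl]-2-oxopropanoate, via ozonide 7 (not isolated)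
Conditions: O3, CH2Cl2, −78 °C; then Me2S, −78 °C → rt; used directly
Reagents that add atoms: ozone, [O-][O+]=O
Why: Ozonolysis of the 1,1-disubstituted acrylate double bond with reductive work-up excises the methylene carbon and unveils the α-keto ester under neutral conditions, so the enolisable benzylic centre next to the ketone should keep its configuration.

Step 6
Reactants: 9 4-(benzyloxy)-3-methoxybenzaldehyde
Product: 10 1-(benzyloxy)-4-ethynyl-2-methoxybenzene
Conditions: dimethyl (1-diazo-2-oxopropyl)phosphonate, K2CO3, MeOH, 0 °C → rt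
Reagents that add atoms: dimethyl (1-diazo-2-oxopropyl)phosphonate, COP(=O)(OC)C(=[N+]=[N-])C(C)=O
Why: Seyferth–Gilbert homologation in the Ohira–Bestmann variant converts the aryl aldehyde into the terminal alkyne under mild carbonate conditions that a benzyl ether tolerates.

Step 7
Reactants: 10 1-(benzyloxy)-4-ethynyl-2-methoxybenzene; 8 methyl (R)-3-(methoxymethoxy)-3-[3-methoxy-4-(tosyloxy)phenyl]-2-oxopropanoate
Product: 13 methyl (2R,3E)-4-[4-(benzyloxy)-3-methoxyphenyl]-2-hydroxy-2-{(R)-(methoxymethoxy)[3-methoxy-4-(tosyloxy)phenyl]methyl}but-3-enoate, via alkenylzirconocene chloride 11 (not isolated), via alkenyl(methyl)zinc 12 (not isolated)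
Conditions: Cp2Zr(H)Cl, CH2Cl2, rt; Me2Zn, toluene, −65 °C; then 8, −65 → 0 °C; aq NaHCO3
Reagents that add atoms: none
Why: syn-Hydrozirconation fixes the (E)-alkene, Zr→Zn transmetalation gives a weakly basic alkenylzinc that adds to the very electrophilic keto group (alkenylzinc 1,2-addition to an α-keto ester), and five-membered chelation of the metal by the ketone and MOM oxygens (Cram chelate model) directs attack to the face anti to the aryl group, which sets the quaternary carbinol (future C3) as R.

Step 8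
Reactants: 13 methyl (2R,3E)-4-[4-(benzyloxy)-3-methoxyphenyl]-2-hydroxy-2-{(R)-(methoxymethoxy)[3-methoxy-4-(tosyloxy)phenyl]methyl}but-3-enoate
Product: 14 methyl (2R,3E)-2-(benzyloxy)-4-[4-(benzyloxy)-3-methoxyphenyl]-2-{(R)-(methoxymethoxy)[3-methoxy-4-(tosyloxy)phenyl]methyl}but-3-enoate
Conditions: NaH, BnBr, Bu4NI (cat.), THF–DMF, 0 °C → rt
Reagents that add atoms: benzyl bromide, BrCc1ccccc1
Why: Williamson etherification of the tertiary sodium alkoxide with iodide catalysis; the alkoxide sits on a quaternary carbon with no α-hydrogen or β-leaving group, so no elimination, epimerisation or alkene migration is open to it.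

Step 9
Reactants: 14 methyl (2R,3E)-2-(benzyloxy)-4-[4-(benzyloxy)-3-methoxyphenyl]-2-{(R)-(methoxymethoxy)[3-methoxy-4-(tosyloxy)phenyl]methyl}but-3-enoate
Product: 15 (1R,4S,5R,8R)-1-(benzyloxy)-4-[4-(benzyloxy)-3-methoxyphenyl]-8-[3-methoxy-4-(tosyloxy)phenyl]-3,7-dioxabicyclo[3.3.0]octan-2-one (cis-fused furofuranone with both aryl groups on the convex face)
Conditions: TMSOTf (0.3 equiv), 2,6-di-tert-butyl-4-methylpyridine (0.1 equiv), CH2Cl2 (0.01 M), −78 → −30 °C; aq NaHCO3
Reagents that add atoms: none
Why: Trimethylsilyl triflate silylates the terminal methoxy oxygen of the MOM group and MeOSiMe3 departs, leaving the O1=C5H2 oxocarbenium ion, which is attacked by the styrene carbon next to C3 (new C4–C5 bond); the para-benzyloxybenzylic cation so formed is trapped by the ester carbonyl oxygen, and the O-methyl lactonium ion passes its methyl group to MeOSiMe3, which releases dimethyl ether and returns the silyl triflate. The closest known reaction type is the Prins cyclisation of alkoxymethyl-ether-derived oxocarbenium ions onto aryl alkenes with ester termination (Prins/lactonisation cascade). The tetrahydrofuran closes 5-exo-trig with respect to the alkene, with the O1=C5 unit inside the new ring as in any Prins closure, and the γ-lactone closes by five-membered (5-exo) attack of the carbonyl oxygen on the exocyclic cationic carbon. C4 is controlled by the quaternary C3: the cation can lactonise only when its carbon sits cis to the ester, whereas the other rotamer places it on the more crowded face beside the benzyloxy and C2-aryl groups and has no ring-closing outlet, so only the cis-fused bicycle should accumulate; the lactone CH(aryl) centre follows from anti addition across the (E)-alkene, which puts that aryl on the convex face, and it is erased in step 10. The step needs ionisation at the MOM terminus and not at the benzylic C2–O bond (or a 2-oxonia-Cope shift), which the electron-poor tosyloxy aryl secures, and attack through the alkene carbon that gives the five- and not the six-membered ether, which the cation-stabilising para-benzyloxyphenyl on the far carbon secures.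

Step 10
Reactants: 15 (1R,4S,5R,8R)-1-(benzyloxy)-4-[4-(benzyloxy)-3-methoxyphenyl]-8-[3-methoxy-4-(tosyloxy)phenyl]-3,7-dioxabicyclo[3.3.0]octan-2-one
Product: 16 (2R,3R,4S)-3-hydroxy-4-(4-hydroxy-3-methoxybenzyl)-2-[3-methoxy-4-(tosyloxy)phenyl]tetrahydrofuran-3-carboxylic acid
Conditions: H2 (1 atm), Pd(OH)2/C, EtOAc–AcOH (10:1), rt; stopped once 15 and its partly reduced forms are consumed
Reagents that add atoms: none
Why: Palladium-catalysed hydrogenolysis removes both O-benzyl groups and cleaves the lactone C–O bond, a benzylic ester next to the by then free para-hydroxyphenyl ring, whereas the ring C2–O1 bond is a hindered benzylic ether on the electron-poor tosyloxy aryl and should persist; C2, C3 and C4 are not touched and the lactone CH(aryl) centre becomes the benzyl CH2.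

Step 11
Reactants: 16 (2R,3R,4S)-3-hydroxy-4-(4-hydroxy-3-methoxybenzyl)-2-[3-methoxy-4-(tosyloxy)phenyl]tetrahydrofuran-3-carboxylic acid
Product: 18 (2R,3S,4S)-4-(4-hydroxy-3-methoxybenzyl)-2-(4-hydroxy-3-methoxyphenyl)-3-(hydroxymethyl)tetrahydrofuran-3-ol, via tosylate triol 17 (not isolated)
Conditions: BH3·SMe2, THF, 0 °C → rt; MeOH quench; then KOH, H2O–1,4-dioxane, 80 °C, argon; acidify to pH 5
Reagents that add atoms: none
Why: Borane reduces the carboxylic acid chemoselectively to the primary alcohol (borane reduction of a carboxylic acid) and leaves the aryl sulfonate alone, and hydroxide in a methanol-free medium then cleaves the aryl tosylate at sulfur (sulfonate ester hydrolysis) without creating a methylating agent; no stereocentre is involved.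

Compound list
1 | vanillin (4-hydroxy-3-methoxybenzaldehyde) | COc1cc(C=O)ccc1O | starting material
2 | 4-formyl-2-methoxyphenyl 4-methylbenzenesulfonate | COc1cc(C=O)ccc1OS(=O)(=O)c1ccc(C)cc1 | intermediate
3 | 1,1,1,3,3,3-hexafluoropropan-2-yl prop-2-enoate | C=CC(=O)OC(C(F)(F)F)C(F)(F)F | starting material
4 | 1,1,1,3,3,3-hexafluoropropan-2-yl (R)-2-{hydroxy[3-methoxy-4-(tosyloxy)phenyl]methyl}prop-2-enoate | C=C(C(=O)OC(C(F)(F)F)C(F)(F)F)[C@H](O)c1ccc(OS(=O)(=O)c2ccc(C)cc2)c(OC)c1 | intermediate
5 | methyl (R)-2-{hydroxy[3-methoxy-4-(tosyloxy)phenyl]methyl}prop-2-enoate | C=C(C(=O)OC)[C@H](O)c1ccc(OS(=O)(=O)c2ccc(C)cc2)c(OC)c1 | intermediate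
6 | methyl (R)-2-{(methoxymethoxy)[3-methoxy-4-(tosyloxy)phenyl]methyl}prop-2-enoate | C=C(C(=O)OC)[C@H](OCOC)c1ccc(OS(=O)(=O)c2ccc(C)cc2)c(OC)c1 | intermediate
7 | methyl 3-{(R)-(methoxymethoxy)[3-methoxy-4-(tosyloxy)phenyl]methyl}-1,2,4-trioxolane-3-carboxylate (ozonide, either configuration at the ring carbon) | COC(=O)C1(OCOO1)[C@H](OCOC)c1ccc(OS(=O)(=O)c2ccc(C)cc2)c(OC)c1 | intermediate
8 | methyl (R)-3-(methoxymethoxy)-3-[3-methoxy-4-(tosyloxy)phenyl]-2-oxopropanoate | COC(=O)C(=O)[C@H](OCOC)c1ccc(OS(=O)(=O)c2ccc(C)cc2)c(OC)c1 | intermediate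
9 | 4-(benzyloxy)-3-methoxybenzaldehyde | COc1cc(C=O)ccc1OCc1ccccc1 | starting material
10 | 1-(benzyloxy)-4-ethynyl-2-methoxybenzene | COc1cc(C#C)ccc1OCc1ccccc1 | intermediate
11 | (E)-[2-(4-benzyloxy-3-methoxyphenyl)ethenyl]chlorobis(cyclopentadienyl)zirconium | COc1cc(/C=C/[Zr](Cl)(C2C=CC=C2)C2C=CC=C2)ccc1OCc1ccccc1 | intermediate
12 | (E)-[2-(4-benzyloxy-3-methoxyphenyl)ethenyl](methyl)zinc | COc1cc(/C=C/[Zn]C)ccc1OCc1ccccc1 | intermediate
13 | methyl (2R,3E)-4-[4-(benzyloxy)-3-methoxyphenyl]-2-hydroxy-2-{(R)-(methoxymethoxy)[3-methoxy-4-(tosyloxy)phenyl]methyl}but-3-enoate | COCO[C@H](c1ccc(OS(=O)(=O)c2ccc(C)cc2)c(OC)c1)[C@@](O)(C(=O)OC)/C=C/c1ccc(OCc2ccccc2)c(OC)c1 | intermediate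
14 | methyl (2R,3E)-2-(benzyloxy)-4-[4-(benzyloxy)-3-methoxyphenyl]-2-{(R)-(methoxymethoxy)[3-methoxy-4-(tosyloxy)phenyl]methyl}but-3-enoate | COCO[C@H](c1ccc(OS(=O)(=O)c2ccc(C)cc2)c(OC)c1)[C@@](OCc1ccccc1)(C(=O)OC)/C=C/c1ccc(OCc2ccccc2)c(OC)c1 | intermediate
15 | (1R,4S,5R,8R)-1-(benzyloxy)-4-[4-(benzyloxy)-3-methoxyphenyl]-8-[3-methoxy-4-(tosyloxy)phenyl]-3,7-dioxabicyclo[3.3.0]octan-2-one | COc1cc(ccc1OCc1ccccc1)[C@H]1OC(=O)[C@@]2(OCc3ccccc3)[C@@H]1CO[C@@H]2c1ccc(OS(=O)(=O)c2ccc(C)cc2)c(OC)c1 | intermediate
16 | (2R,3R,4S)-3-hydroxy-4-(4-hydroxy-3-methoxybenzyl)-2-[3-methoxy-4-(tosyloxy)phenyl]tetrahydrofuran-3-carboxylic acid | COc1cc(C[C@H]2CO[C@H](c3ccc(OS(=O)(=O)c4ccc(C)cc4)c(OC)c3)[C@@]2(O)C(=O)O)ccc1O | intermediate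
17 | 4-[(2R,3S,4S)-3-hydroxy-4-(4-hydroxy-3-methoxybenzyl)-3-(hydroxymethyl)tetrahydrofuran-2-yl]-2-methoxyphenyl 4-methylbenzenesulfonate | COc1cc(C[C@H]2CO[C@H](c3ccc(OS(=O)(=O)c4ccc(C)cc4)c(OC)c3)[C@@]2(O)CO)ccc1O | intermediate
18 | (2R,3S,4S)-4-(4-hydroxy-3-methoxybenzyl)-2-(4-hydroxy-3-methoxyphenyl)-3-(hydroxymethyl)tetrahydrofuran-3-ol | COc1cc(C[C@H]2CO[C@H](c3ccc(O)c(OC)c3)[C@@]2(O)CO)ccc1O | target

Total step count: 11. Longest linear sequence: 10 steps (steps 1–5 and 7–11); step 6 is a one-step side branch.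

Steps most likely to fail

1. Step 9. What may go wrong: ionisation at the tertiary allylic C3–O bond instead of the MOM terminus, participation of the benzyl ether oxygen in the oxocarbenium ion with loss of the benzyl group, or a cation that is not closed to the lactone. Fallback, setting out from 13 and coming back at 16: the benzylation is left out. A catalytic amount of TMSOTf in CH2Cl2 at −78 °C should let the free tertiary hydroxyl capture the oxocarbenium ion, with loss of methanol, to give the cyclic formaldehyde acetal methyl (4R,5R)-4-[(E)-2-(4-benzyloxy-3-methoxyphenyl)ethenyl]-5-[3-methoxy-4-(tosyloxy)phenyl]-1,3-dioxolane-4-carboxylate F1. TiCl4 in CH2Cl2 (−78 → −30 °C) then opens this acetal at the tertiary oxygen, which becomes a titanium alkoxide and so is neither a good leaving group nor a participating ether. The same O1=C5 oxocarbenium ion cyclises onto the styrene, and chloride removes the ester methyl as chloromethane, giving (1R,4S,5R,8R)-4-[4-(benzyloxy)-3-methoxyphenyl]-1-hydroxy-8-[3-methoxy-4-(tosyloxy)phenyl]-3,7-dioxabicyclo[3.3.0]octan-2-one F2. Hydrogenolysis of F2 under the conditions of step 10 gives 16.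

2. Step 7. What may go wrong: poor facial selectivity if chelation through the MOM oxygen does not dominate, or enolisation of the keto ester with loss of configuration at C2 before addition. Fallback, setting out from 8 and coming back at 13: 8 is precomplexed with MgBr2·OEt2 in CH2Cl2 at −78 °C and treated with vinylmagnesium bromide. This small, fast Grignard reagent should add under classical magnesium chelate control to give methyl (2R)-2-hydroxy-2-{(R)-(methoxymethoxy)[3-methoxy-4-(tosyloxy)phenyl]methyl}but-3-enoate F3. The aryl group is then attached by a Mizoroki–Heck reaction (Pd(OAc)2, Bu4NCl, NaHCO3, DMF, 60 °C) with 1-(benzyloxy)-4-iodo-2-methoxybenzene F4, made from commercial 4-iodo-2-methoxyphenol with benzyl bromide and K2CO3. Because C3 carries no hydrogen, β-hydride elimination can only give the (E)-styrene 13.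

3. Step 10. What may go wrong: over-reduction by hydrogenolysis of the ring C2–O1 bond, or incomplete cleavage of the lactone C–O bond. Fallback, setting out from 15 and coming back at 16: hydrogen gas is avoided. Et3SiH with BF3·OEt2 in CH2Cl2 (−40 → 0 °C) should ionise only the lactone C–O bond beside the para-benzyloxyphenyl ring and reduce the cation (ionic hydrogenation), giving (2R,3R,4S)-3-(benzyloxy)-4-[4-(benzyloxy)-3-methoxybenzyl]-2-[3-methoxy-4-(tosyloxy)phenyl]tetrahydrofuran-3-carboxylic acid F5. Both benzyl ethers are then removed with BCl3 and pentamethylbenzene in CH2Cl2 at −78 °C, which gives 16.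

Further compounds
F1 | step 9 | methyl (4R,5R)-4-[(E)-2-(4-benzyloxy-3-methoxyphenyl)ethenyl]-5-[3-methoxy-4-(tosyloxy)phenyl]-1,3-dioxolane-4-carboxylate | C1O[C@H](c2ccc(OS(=O)(=O)c3ccc(C)cc3)c(OC)c2)[C@@](O1)(C(=O)OC)/C=C/c1ccc(OCc2ccccc2)c(OC)c1
F2 | step 9 | (1R,4S,5R,8R)-4-[4-(benzyloxy)-3-methoxyphenyl]-1-hydroxy-8-[3-methoxy-4-(tosyloxy)phenyl]-3,7-dioxabicyclo[3.3.0]octan-2-one | COc1cc(ccc1OCc1ccccc1)[C@H]1OC(=O)[C@@]2(O)[C@@H]1CO[C@@H]2c1ccc(OS(=O)(=O)c2ccc(C)cc2)c(OC)c1
F3 | step 7 | methyl (2R)-2-hydroxy-2-{(R)-(methoxymethoxy)[3-methoxy-4-(tosyloxy)phenyl]methyl}but-3-enoate | COCO[C@H](c1ccc(OS(=O)(=O)c2ccc(C)cc2)c(OC)c1)[C@@](O)(C(=O)OC)C=C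
F4 | step 7 | 1-(benzyloxy)-4-iodo-2-methoxybenzene | COc1cc(I)ccc1OCc1ccccc1
F5 | step 10 | (2R,3R,4S)-3-(benzyloxy)-4-[4-(benzyloxy)-3-methoxybenzyl]-2-[3-methoxy-4-(tosyloxy)phenyl]tetrahydrofuran-3-carboxylic acid | COc1cc(C[C@H]2CO[C@H](c3ccc(OS(=O)(=O)c4ccc(C)cc4)c(OC)c3)[C@@]2(OCc5ccccc5)C(=O)O)ccc1OCc1ccccc1
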